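**Strategy.** Everything rests on opening the 19-membered ansa lactam at the anilide N–C20 bond of the benzene ring; C20 is meta to the phenolic carbon C18 and to C16, which carries the benzylic carbinol C15. A bromine at C20 is carried inert through the whole chain assembly and is finally displaced by the terminal C1 carboxamide nitrogen in an intramolecular copper-mediated Goldberg amidation, which closes the macrocycle and creates the anilide in one operation. The precursor is the fully silylated acyclic bromoarene dienamide 24, built from a C1–C7 aldehyde and a C8–C21 alkyne joined by hydrozirconation and chelation-controlled alkenylzinc addition.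

Key step: step 19

Remark: locants C1–C21 follow the ansa chain of the target (C1 amide carbonyl, C15 benzylic carbinol, C16–C21 benzene ring with OH on C18 and N on C20); descriptors are CIP descriptors of the compound named. Ar = 3-bromo-5-[(triisopropylsilyl)oxy]phenyl, TBS = tert-butyldimethylsilyl, TIPS = triisopropylsilyl, Tr = triphenylmethyl.
Remark: compounds 1 and 8, (Z)-crotylboronic acid pinacol ester and 1-propynyllithium are taken as commercial.

Step 1
Reactants: 1 (S)-glycidyl trityl ether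
Product: 2 (S)-1-(triphenylmethoxy)hex-5-en-2-ol
Conditions: allylMgBr, CuI (10 mol %), THF, −30 °C
Reagents that add atoms: allylmagnesium bromide, C=CC[Mg]Br
Why: Copper-catalysed Grignard opening of the terminal epoxide is an SN2 attack at the unsubstituted carbon, so the stereocentre (future C6) is untouched and C3–C5 arrive as a terminal alkene.

Step 2
Reactants: 2 (S)-1-(triphenylmethoxy)hex-5-en-2-ol
Product: 3 (S)-2-methoxy-1-(triphenylmethoxy)hex-5-ene
Conditions: NaH, MeI, THF, 0 °C to rt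
Reagents that add atoms: iodomethane, CI
Why: Williamson etherification of the secondary alkoxide installs the C6 methoxy group without touching the stereocentre, and the trityl ether cannot migrate.

Step 3
Reactants: 3 (S)-2-methoxy-1-(triphenylmethoxy)hex-5-ene
Product: 5 methyl (2E,6S)-6-methoxy-2-methyl-7-(triphenylmethoxy)hept-2-enoate, via aldehyde 4 (not isolated)
Conditions: O3, CH2Cl2, −78 °C; PPh3; then Ph3P=C(Me)CO2Me, rt
Reagents that add atoms: methyl 2-(triphenylphosphoranylidene)propanoate, COC(=O)C(C)=P(c1ccccc1)(c1ccccc1)c1ccccc1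
Why: Ozonolysis with reductive work-up gives the aldehyde, and Wittig olefination with the stabilised α-methyl ylide should give the (E)-trisubstituted enoate.

Step 4
Reactants: 5 methyl (2E,6S)-6-methoxy-2-methyl-7-(triphenylmethoxy)hept-2-enoate
Product: 6 methyl (2E,6S)-7-hydroxy-6-methoxy-2-methylhept-2-enoate
Conditions: TsOH·H2O (cat.), MeOH/CH2Cl2, rt
Reagents that add atoms: none
Why: Acid-catalysed solvolysis of the trityl ether (SN1, trityl cation trapped by methanol) frees the primary alcohol while the methyl ether and the methyl enoate are inert.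

Step 5
Reactants: 6 methyl (2E,6S)-7-hydroxy-6-methoxy-2-methylhept-2-enoate
Product: 7 methyl (2E,6S)-6-methoxy-2-methyl-7-oxohept-2-enoate
Conditions: Dess–Martin periodinane, NaHCO3, CH2Cl2, 0 °C; used at once
Reagents that add atoms: none
Why: Buffered Dess–Martin oxidation is non-enolising, so the configurationally labile α-methoxy aldehyde should form without epimerisation at C6.

Step 6
Reactants: 8 3-bromo-5-hydroxybenzaldehyde
Product: 9 3-bromo-5-[(triisopropylsilyl)oxy]benzaldehyde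
Conditions: TIPSCl, imidazole, DMF, rt
Reagents that add atoms: triisopropylsilyl chloride, CC(C)[Si](Cl)(C(C)C)C(C)C
Why: Imidazole-promoted O-silylation masks the phenol as a robust silyl ether that fluoride removes at the end.

Step 7
Reactants: 9 3-bromo-5-[(triisopropylsilyl)oxy]benzaldehyde
Product: 10 (1R,2S)-1-Ar-2-methylbut-3-en-1-ol
Conditions: (Z)-crotylboronic acid pinacol ester, (R)-3,3'-bis(2,4,6-triisopropylphenyl)-1,1'-binaphthyl-2,2'-diyl hydrogen phosphate [(R)-TRIP] (5 mol %), toluene, −30 °C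
Reagents that add atoms: (Z)-crotylboronic acid pinacol ester, C/C=C\CB1OC(C)(C)C(C)(C)O1
Why: Chiral-phosphoric-acid-catalysed crotylboration runs through a closed chair transition state, so the (Z)-boronate gives the syn C14-methyl/C15-hydroxyl pair, and the catalyst enantiomer, chosen to direct attack to the Re face of the aldehyde, sets 15R and 14S.

Step 8
Reactants: 10 (1R,2S)-1-Ar-2-methylbut-3-en-1-ol
Product: 11 (1R,2S)-1-Ar-1-(TBSO)-2-methylbut-3-ene
Conditions: TBSOTf, 2,6-lutidine, CH2Cl2, −78 to 0 °C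
Reagents that add atoms: tert-butyldimethylsilyl triflate, CC(C)(C)[Si](C)(C)OS(=O)(=O)C(F)(F)F
Why: Silyl triflate silylation protects the benzylic alcohol so that it cannot form a lactol with the aldehyde made in step 10.

Step 9
Reactants: 11 (1R,2S)-1-Ar-1-(TBSO)-2-methylbut-3-ene
Product: 13 (3S,4R)-4-Ar-4-(TBSO)-3-methylbutan-1-ol, via alkylborane 12 (not isolated)
Conditions: 9-BBN, THF, 0 °C to rt; NaBO3·4H2O, THF/H2O, rt
Reagents that add atoms: sodium perborate tetrahydrate (source of the hydroxyl oxygen), [Na+].[O-]OB=O.O.O.O.O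
Why: Hydroboration–oxidation with bulky 9-BBN places boron on the terminal carbon, and perborate oxidises the C–B bond mildly enough for the aryl silyl ether.

Step 10
Reactants: 13 (3S,4R)-4-Ar-4-(TBSO)-3-methylbutan-1-ol
Product: 14 (3S,4R)-4-Ar-4-(TBSO)-3-methylbutanal
Conditions: Dess–Martin periodinane, NaHCO3, CH2Cl2, rt
Reagents that add atoms: none
Why: Dess–Martin oxidation gives the C12 aldehyde without touching the silyl ethers or the aryl bromide.

Step 11
Reactants: 14 (3S,4R)-4-Ar-4-(TBSO)-3-methylbutanal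
Product: 15 (2E,4S,6S,7R)-7-Ar-7-(TBSO)-6-methylhept-2-en-4-ol
Conditions: propyne, (c-C6H11)2BH, toluene, 0 °C; Me2Zn, −78 °C; (+)-3-exo-morpholinoisoborneol [(+)-MIB] (5 mol %); then 14, −10 °C
Reagents that add atoms: propyne, CC#C
Why: Catalytic asymmetric alkenylzinc addition, in which syn-hydroboration of propyne fixes the (E)-alkene, boron-to-zinc exchange gives the alkenylzinc, and the amino-alcohol ligand enantiomer, chosen to deliver the alkenyl group to the Re face, sets 12S.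

Step 12
Reactants: 15 (2E,4S,6S,7R)-7-Ar-7-(TBSO)-6-methylhept-2-en-4-ol
Product: 16 (1S,3S,4R)-4-Ar-4-(TBSO)-3-methyl-1-[(2S,3S)-3-methyloxiran-2-yl]butan-1-ol
Conditions: Ti(OiPr)4 (20 mol %), L-(+)-diisopropyl tartrate (24 mol %), t-BuOOH, 4 Å molecular sieves, CH2Cl2, −20 °C
Reagents that add atoms: tert-butyl hydroperoxide, CC(C)(C)OO
Why: Sharpless asymmetric epoxidation of the secondary (E)-allylic alcohol in its matched sense (L-(+)-tartrate epoxidises the (S)-carbinol fast) should give the anti (erythro) trans-epoxy alcohol, so C12 relays its configuration to C11 and C10, while any C12 epimer from step 11 reacts slowly and is left behind.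

Step 13
Reactants: 16 (1S,3S,4R)-4-Ar-4-(TBSO)-3-methyl-1-[(2S,3S)-3-methyloxiran-2-yl]butan-1-ol
Product: 17 (2R,3S)-2-[(1S,3S,4R)-4-Ar-4-(TBSO)-1-methoxy-3-methylbutyl]-3-methyloxirane
Conditions: NaH, MeI, THF, 0 °C
Reagents that add atoms: iodomethane, CI
Why: Williamson etherification in aprotic medium at low temperature should methylate the C12 alkoxide faster than Payne rearrangement can occur.

Step 14
Reactants: 17 (2R,3S)-2-[(1S,3S,4R)-4-Ar-4-(TBSO)-1-methoxy-3-methylbutyl]-3-methyloxirane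
Product: 18 (4S,5R,6S,8S,9R)-9-Ar-9-(TBSO)-6-methoxy-4,8-dimethylnon-2-yn-5-ol
Conditions: 1-propynyllithium, BF3·OEt2, THF, −78 °C
Reagents that add atoms: 1-propynyllithium, [Li]C#CC
Why: Lewis-acid-promoted acetylide opening of the epoxide is an SN2 reaction with inversion at C10, the carbon remote from the deactivating C12 methoxy group, which turns the trans-epoxide into the syn C10-methyl/C11-hydroxyl pair and brings in C8, C9 and the C8 methyl group.

Step 15
Reactants: 18 (4S,5R,6S,8S,9R)-9-Ar-9-(TBSO)-6-methoxy-4,8-dimethylnon-2-yn-5-ol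
Product: 19 (4S,5R,6S,8S,9R)-9-Ar-5,9-bis(TBSO)-6-methoxy-4,8-dimethylnon-2-yne
Conditions: TBSOTf, 2,6-lutidine, CH2Cl2, 0 °C
Reagents that add atoms: tert-butyldimethylsilyl triflate, CC(C)(C)[Si](C)(C)OS(=O)(=O)C(F)(F)F
Why: Silyl triflate silylation protects the hindered C11 alcohol before the organometallic fragment union.

Step 16
Reactants: 19 (4S,5R,6S,8S,9R)-9-Ar-5,9-bis(TBSO)-6-methoxy-4,8-dimethylnon-2-yne; 7 methyl (2E,6S)-6-methoxy-2-methyl-7-oxohept-2-enoate
Product: 22 methyl (2E,6S,7S,8E,10S,11R,12S,14S,15R)-15-Ar-11,15-bis(TBSO)-7-hydroxy-6,12-dimethoxy-2,8,10,14-tetramethylpentadeca-2,8-dienoate, via alkenylzirconocene chloride 20 (not isolated), via alkenyl(methyl)zinc 21 (not isolated)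
Conditions: 19, Cp2Zr(H)Cl, CH2Cl2, rt to 40 °C; Me2Zn, toluene, −65 °C; then 7, −65 to 0 °C
Reagents that add atoms: none
Why: Hydrozirconation adds Zr–H syn across the alkyne with zirconium on the less hindered methyl-bearing C8 (fixing the 8E alkene), zirconium-to-zinc transmetalation gives an alkenylzinc that adds to the aldehyde, and a five-membered zinc chelate between the aldehyde oxygen and the C6 methoxy group (Cram chelate model) should direct attack to the 6,7-syn (7S) alcohol.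

Step 17
Reactants: 22 methyl (2E,6S,7S,8E,10S,11R,12S,14S,15R)-15-Ar-11,15-bis(TBSO)-7-hydroxy-6,12-dimethoxy-2,8,10,14-tetramethylpentadeca-2,8-dienoate
Product: 23 methyl (2E,6S,7S,8E,10S,11R,12S,14S,15R)-15-Ar-7,11,15-tris(TBSO)-6,12-dimethoxy-2,8,10,14-tetramethylpentadeca-2,8-dienoate
Conditions: TBSOTf, 2,6-lutidine, CH2Cl2, −78 to 0 °C
Reagents that add atoms: tert-butyldimethylsilyl triflate, CC(C)(C)[Si](C)(C)OS(=O)(=O)C(F)(F)F
Why: Silyl triflate silylation of the C7 allylic alcohol leaves the amide made next as the only N–H or O–H nucleophile in the cyclisation substrate.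

Step 18
Reactants: 23 methyl (2E,6S,7S,8E,10S,11R,12S,14S,15R)-15-Ar-7,11,15-tris(TBSO)-6,12-dimethoxy-2,8,10,14-tetramethylpentadeca-2,8-dienoate
Product: 24 (2E,6S,7S,8E,10S,11R,12S,14S,15R)-15-Ar-7,11,15-tris(TBSO)-6,12-dimethoxy-2,8,10,14-tetramethylpentadeca-2,8-dienamide
Conditions: AlMe3, NH4Cl, toluene, 50 °C
Reagents that add atoms: ammonium chloride, [NH4+].[Cl-]
Why: Aminolysis of the methyl ester by the aluminium amide formed from AlMe3 and NH4Cl (Weinreb-type amidation) gives the primary amide directly and avoids hydroxide, which would endanger the aryl silyl ether.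

Step 19
Reactants: 24 (2E,6S,7S,8E,10S,11R,12S,14S,15R)-15-Ar-7,11,15-tris(TBSO)-6,12-dimethoxy-2,8,10,14-tetramethylpentadeca-2,8-dienamide
Product: 25 7,11,15-tris-O-TBS-18-O-TIPS macrolactam (6S,7S,10S,11R,12S,14S,15R; 2E,8E)
Conditions: CuI (0.5 equiv), N,N'-dimethylethylenediamine (1 equiv), K2CO3 (3 equiv), toluene (2 mM), 100 °C
Reagents that add atoms: none
Why: Goldberg amidation: K2CO3 deprotonates the primary amide on the diamine-ligated monovalent copper centre to give a copper amidate, which activates the C20–Br bond (oxidative addition to a trivalent copper aryl amidate) and forms the N–C20 bond by reductive elimination. The closest known reaction type is the copper/1,2-diamine N-arylation of primary amides with aryl bromides, which is also established in its intramolecular, macrolactam-forming version. The one ring closed is the 19-membered ansa lactam (N, C1–C15, C16, C21, C20), formed by end-to-end N-arylation with the C–Br bond exocyclic to the forming ring. No stereocentre is created, and the seven existing ones and both (E)-alkenes are remote from the reacting centres. The step needs N- over O-arylation and intra- over intermolecular coupling: every hydroxyl is silylated so the CONH2 group is the only acidic nucleophile, the bromide is flanked by two ring hydrogens and is unhindered, and high dilution together with the two rigid (E)-trisubstituted alkenes should favour cyclisation.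

Step 20
Reactants: 25 7,11,15-tris-O-TBS-18-O-TIPS macrolactam
Product: 26 target macrolactam CNP0366451.1
Conditions: HF·pyridine, pyridine, THF, 0 °C to rt
Reagents that add atoms: none
Why: Fluoride-mediated desilylation, driven by the strong Si–F bond, should remove the three TBS ethers and the aryl TIPS ether in one buffered operation that leaves the allylic and benzylic alcohols, the anilide and the (E)-alkenes intact.

**Compound list**

1 | (S)-2-[(triphenylmethoxy)methyl]oxirane [(S)-glycidyl trityl ether] | C(c1ccccc1)(c1ccccc1)(c1ccccc1)OC[C@@H]1CO1 | starting material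
2 | (S)-1-(triphenylmethoxy)hex-5-en-2-ol | C(c1ccccc1)(c1ccccc1)(c1ccccc1)OC[C@@H](O)CCC=C | intermediate
3 | (S)-2-methoxy-1-(triphenylmethoxy)hex-5-ene | C(c1ccccc1)(c1ccccc1)(c1ccccc1)OC[C@@H](OC)CCC=C | intermediate
4 | (S)-4-methoxy-5-(triphenylmethoxy)pentanal | C(c1ccccc1)(c1ccccc1)(c1ccccc1)OC[C@@H](OC)CCC=O | intermediate
5 | methyl (2E,6S)-6-methoxy-2-methyl-7-(triphenylmethoxy)hept-2-enoate | C(c1ccccc1)(c1ccccc1)(c1ccccc1)OC[C@@H](OC)CC/C=C(\C)C(=O)OC | intermediate
6 | methyl (2E,6S)-7-hydroxy-6-methoxy-2-methylhept-2-enoate | OC[C@@H](OC)CC/C=C(\C)C(=O)OC | intermediate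
7 | methyl (2E,6S)-6-methoxy-2-methyl-7-oxohept-2-enoate (C1–C7 aldehyde) | O=C[C@@H](OC)CC/C=C(\C)C(=O)OC | intermediate
8 | 3-bromo-5-hydroxybenzaldehyde | O=Cc1cc(O)cc(Br)c1 | starting material
9 | 3-bromo-5-[(triisopropylsilyl)oxy]benzaldehyde | O=Cc1cc(O[Si](C(C)C)(C(C)C)C(C)C)cc(Br)c1 | intermediate
10 | (1R,2S)-1-Ar-2-methylbut-3-en-1-ol (14S,15R) | C=C[C@H](C)[C@@H](O)c1cc(O[Si](C(C)C)(C(C)C)C(C)C)cc(Br)c1 | intermediate
11 | (1R,2S)-1-Ar-1-(TBSO)-2-methylbut-3-ene | C=C[C@H](C)[C@@H](O[Si](C)(C)C(C)(C)C)c1cc(O[Si](C(C)C)(C(C)C)C(C)C)cc(Br)c1 | intermediate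
12 | 9-[(3S,4R)-4-Ar-4-(TBSO)-3-methylbutyl]-9-borabicyclo[3.3.1]nonane | C(C[C@H](C)[C@@H](O[Si](C)(C)C(C)(C)C)c1cc(O[Si](C(C)C)(C(C)C)C(C)C)cc(Br)c1)B1C2CCCC1CCC2 | intermediate
13 | (3S,4R)-4-Ar-4-(TBSO)-3-methylbutan-1-ol | OCC[C@H](C)[C@@H](O[Si](C)(C)C(C)(C)C)c1cc(O[Si](C(C)C)(C(C)C)C(C)C)cc(Br)c1 | intermediate
14 | (3S,4R)-4-Ar-4-(TBSO)-3-methylbutanal (C12 aldehyde) | O=CC[C@H](C)[C@@H](O[Si](C)(C)C(C)(C)C)c1cc(O[Si](C(C)C)(C(C)C)C(C)C)cc(Br)c1 | intermediate
15 | (2E,4S,6S,7R)-7-Ar-7-(TBSO)-6-methylhept-2-en-4-ol (12S,14S,15R) | C/C=C/[C@@H](O)C[C@H](C)[C@@H](O[Si](C)(C)C(C)(C)C)c1cc(O[Si](C(C)C)(C(C)C)C(C)C)cc(Br)c1 | intermediate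
16 | (1S,3S,4R)-4-Ar-4-(TBSO)-3-methyl-1-[(2S,3S)-3-methyloxiran-2-yl]butan-1-ol (anti trans-epoxy alcohol) | C[C@@H]1O[C@H]1[C@@H](O)C[C@H](C)[C@@H](O[Si](C)(C)C(C)(C)C)c1cc(O[Si](C(C)C)(C(C)C)C(C)C)cc(Br)c1 | intermediate
17 | (2R,3S)-2-[(1S,3S,4R)-4-Ar-4-(TBSO)-1-methoxy-3-methylbutyl]-3-methyloxirane | C[C@@H]1O[C@H]1[C@@H](OC)C[C@H](C)[C@@H](O[Si](C)(C)C(C)(C)C)c1cc(O[Si](C(C)C)(C(C)C)C(C)C)cc(Br)c1 | intermediate
18 | (4S,5R,6S,8S,9R)-9-Ar-9-(TBSO)-6-methoxy-4,8-dimethylnon-2-yn-5-ol (10S,11R,12S,14S,15R) | CC#C[C@H](C)[C@@H](O)[C@@H](OC)C[C@H](C)[C@@H](O[Si](C)(C)C(C)(C)C)c1cc(O[Si](C(C)C)(C(C)C)C(C)C)cc(Br)c1 | intermediate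
19 | (4S,5R,6S,8S,9R)-9-Ar-5,9-bis(TBSO)-6-methoxy-4,8-dimethylnon-2-yne (C8–C21 alkyne) | CC#C[C@H](C)[C@@H](O[Si](C)(C)C(C)(C)C)[C@@H](OC)C[C@H](C)[C@@H](O[Si](C)(C)C(C)(C)C)c1cc(O[Si](C(C)C)(C(C)C)C(C)C)cc(Br)c1 | intermediate
20 | chlorobis(cyclopentadienyl)[(2E,4S,5R,6S,8S,9R)-9-Ar-5,9-bis(TBSO)-6-methoxy-4,8-dimethylnon-2-en-2-yl]zirconium (cyclopentadienyl drawn σ-bound) | C/C(=C\[C@H](C)[C@@H](O[Si](C)(C)C(C)(C)C)[C@@H](OC)C[C@H](C)[C@@H](O[Si](C)(C)C(C)(C)C)c1cc(O[Si](C(C)C)(C(C)C)C(C)C)cc(Br)c1)[Zr](Cl)(C1C=CC=C1)C1C=CC=C1 | intermediate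
21 | methyl[(2E,4S,5R,6S,8S,9R)-9-Ar-5,9-bis(TBSO)-6-methoxy-4,8-dimethylnon-2-en-2-yl]zinc | C/C(=C\[C@H](C)[C@@H](O[Si](C)(C)C(C)(C)C)[C@@H](OC)C[C@H](C)[C@@H](O[Si](C)(C)C(C)(C)C)c1cc(O[Si](C(C)C)(C(C)C)C(C)C)cc(Br)c1)[Zn]C | intermediate
22 | methyl (2E,6S,7S,8E,10S,11R,12S,14S,15R)-15-Ar-11,15-bis(TBSO)-7-hydroxy-6,12-dimethoxy-2,8,10,14-tetramethylpentadeca-2,8-dienoate | COC(=O)/C(C)=C/CC[C@H](OC)[C@@H](O)/C(C)=C/[C@H](C)[C@@H](O[Si](C)(C)C(C)(C)C)[C@@H](OC)C[C@H](C)[C@@H](O[Si](C)(C)C(C)(C)C)c1cc(O[Si](C(C)C)(C(C)C)C(C)C)cc(Br)c1 | intermediate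
23 | methyl (2E,6S,7S,8E,10S,11R,12S,14S,15R)-15-Ar-7,11,15-tris(TBSO)-6,12-dimethoxy-2,8,10,14-tetramethylpentadeca-2,8-dienoate | COC(=O)/C(C)=C/CC[C@H](OC)[C@@H](O[Si](C)(C)C(C)(C)C)/C(C)=C/[C@H](C)[C@@H](O[Si](C)(C)C(C)(C)C)[C@@H](OC)C[C@H](C)[C@@H](O[Si](C)(C)C(C)(C)C)c1cc(O[Si](C(C)C)(C(C)C)C(C)C)cc(Br)c1 | intermediate
24 | (2E,6S,7S,8E,10S,11R,12S,14S,15R)-15-Ar-7,11,15-tris(TBSO)-6,12-dimethoxy-2,8,10,14-tetramethylpentadeca-2,8-dienamide | NC(=O)/C(C)=C/CC[C@H](OC)[C@@H](O[Si](C)(C)C(C)(C)C)/C(C)=C/[C@H](C)[C@@H](O[Si](C)(C)C(C)(C)C)[C@@H](OC)C[C@H](C)[C@@H](O[Si](C)(C)C(C)(C)C)c1cc(O[Si](C(C)C)(C(C)C)C(C)C)cc(Br)c1 | intermediate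
25 | 7,11,15-tris-O-TBS-18-O-TIPS macrolactam (6S,7S,10S,11R,12S,14S,15R; 2E,8E) | CO[C@H]1C[C@H](C)[C@@H](O[Si](C)(C)C(C)(C)C)c2cc(O[Si](C(C)C)(C(C)C)C(C)C)cc(c2)NC(=O)/C(C)=C/CC[C@H](OC)[C@@H](O[Si](C)(C)C(C)(C)C)/C(C)=C/[C@H](C)[C@H]1O[Si](C)(C)C(C)(C)C | intermediate
26 | CNP0366451.1, 19-membered ansa lactam (6S,7S,10S,11R,12S,14S,15R; 2E,8E) | CO[C@H]1C[C@H](C)[C@@H](O)c2cc(O)cc(c2)NC(=O)/C(C)=C/CC[C@H](OC)[C@@H](O)/C(C)=C/[C@H](C)[C@H]1O | target

**Step count.** Total: 20 steps (steps 1–5 give aldehyde 7, steps 6–15 give alkyne 19, steps 16–20 join the fragments and finish). Longest linear sequence: 15 steps (8 to 26, steps 6–20).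

**Steps most likely to fail**

1. Step 19. The cyclisation may be slow, so that intermolecular amidation (oligomers), protodebromination or loss of the aryl silyl ether under hot carbonate compete. The fallback sets out from 24 and makes the same N–C20 bond with reversed polarity at room temperature. Miyaura borylation (Pd(OAc)2, XPhos, B2(OH)4, KOAc, EtOH, 80 °C) would give the arylboronic acid F1. Oxidative Chan–Lam N-arylation of the primary amide (Cu(OAc)2, pyridine, 4 Å molecular sieves, CH2Cl2, air, rt, high dilution) would then close the ring and return to 25.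

2. Step 16. Chelation control may be incomplete, giving poor facial selectivity at C7, or the α-methoxy aldehyde may epimerise before addition. The fallback sets out from 19 and 7 and fixes C7 by reagent control instead of substrate chelation. The coupling is run as before, and the mixture of 22 and its C7 epimer F2 is oxidised with Dess–Martin periodinane to the enone F3. Corey–Bakshi–Shibata reduction of F3 ((S)-2-methyl-CBS-oxazaborolidine, catecholborane, toluene, −78 °C; the alkenyl group acting as the large substituent) should then give the 7S alcohol and return to 22.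

3. Step 18. Aminolysis of the hindered conjugated ester may be sluggish, with the aluminium amide attacking the aryl silyl ether instead. The fallback sets out from 23. Neutral ester cleavage with Me3SnOH (1,2-dichloroethane, 80 °C) would give the carboxylic acid F4. Activation with isobutyl chloroformate and N-methylmorpholine (THF, −15 °C) would give the mixed carbonic anhydride F5, which is treated in the same flask with ammonia and returns to 24.

**Further compounds**

F1 | step 19 | arylboronic acid of 24 (B(OH)2 in place of Br at C20) | NC(=O)/C(C)=C/CC[C@H](OC)[C@@H](O[Si](C)(C)C(C)(C)C)/C(C)=C/[C@H](C)[C@@H](O[Si](C)(C)C(C)(C)C)[C@@H](OC)C[C@H](C)[C@@H](O[Si](C)(C)C(C)(C)C)c1cc(O[Si](C(C)C)(C(C)C)C(C)C)cc(B(O)O)c1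
F2 | step 16 | (7R)-epimer of 22 | COC(=O)/C(C)=C/CC[C@H](OC)[C@H](O)/C(C)=C/[C@H](C)[C@@H](O[Si](C)(C)C(C)(C)C)[C@@H](OC)C[C@H](C)[C@@H](O[Si](C)(C)C(C)(C)C)c1cc(O[Si](C(C)C)(C(C)C)C(C)C)cc(Br)c1
F3 | step 16 | C7 enone (7-oxo analogue of 22) | COC(=O)/C(C)=C/CC[C@H](OC)C(=O)/C(C)=C/[C@H](C)[C@@H](O[Si](C)(C)C(C)(C)C)[C@@H](OC)C[C@H](C)[C@@H](O[Si](C)(C)C(C)(C)C)c1cc(O[Si](C(C)C)(C(C)C)C(C)C)cc(Br)c1
F4 | step 18 | carboxylic acid of 23 | OC(=O)/C(C)=C/CC[C@H](OC)[C@@H](O[Si](C)(C)C(C)(C)C)/C(C)=C/[C@H](C)[C@@H](O[Si](C)(C)C(C)(C)C)[C@@H](OC)C[C@H](C)[C@@H](O[Si](C)(C)C(C)(C)C)c1cc(O[Si](C(C)C)(C(C)C)C(C)C)cc(Br)c1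
F5 | step 18 | mixed isobutyl carbonic anhydride of F4 | CC(C)COC(=O)OC(=O)/C(C)=C/CC[C@H](OC)[C@@H](O[Si](C)(C)C(C)(C)C)/C(C)=C/[C@H](C)[C@@H](O[Si](C)(C)C(C)(C)C)[C@@H](OC)C[C@H](C)[C@@H](O[Si](C)(C)C(C)(C)C)c1cc(O[Si](C(C)C)(C(C)C)C(C)C)cc(Br)c1
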